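**Plan**
1. Retrosynthesis cuts, in order: the aryl–vinyl bond of the stilbene (Heck reaction on a 4-bromo-dihydrobenzofuran); the C2–C3 bond of the styryl-bearing dihydrobenzofuran (Rh-carbene C–H insertion); the aryl–C(=O) bond that joins the two halves (aryllithium + aldehyde); last, the C2–C3 bond of the 7-hydroxy-dihydrobenzofuran fused to the central catechol-type ring.
2. That last ring is not closed in its final size. Its C2 is benzylic and carries the ring oxygen, its C3 is doubly benzylic, so the C2–C3 bond can be made by excising a nitrogen placed between them: a six-membered 3-nitroso-1,3-benzoxazine loses N2 through its isodiazene and contracts to the five-membered ring.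
3. Forward: 5-bromo-o-vanillin → sulfinyl-imine arylation → aminophenol → N-nitroso benzoxazine (aminal with 4-anisaldehyde) → ring contraction to the 5-bromo-dihydrobenzofuran → Br–Li exchange, addition to the ring-A aldehyde, oxidation, hydrazone → C–H insertion closes the second dihydrobenzofuran → BBr3/Ac2O → Heck → deacetylation.
4. Stereochemistry: C3 of the contracted ring comes from the (S)-tert-butanesulfinyl auxiliary and is carried through the N2 extrusion; C3 of the second ring comes from the chiral Rh(II) catalyst; both C2 centres end trans (retention in the extrusion, and acid equilibration of the labile benzylic C2–O bond in the BBr3 step).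
5. Helpers and their removal: sulfinyl and MOM groups (step 4), ring nitrogen with its N=O (step 6), methyl ethers (step 12), acetates (step 14).

Key step: step 6

**Assumptions (remarks on the chemistry)**
- Step 3 is assumed to follow the usual chelated chair model for N-tert-butanesulfinyl aldimines ((S)-auxiliary gives the (R)-carbon); if the ortho-OMOM group reverses the sense, (R)-tert-butanesulfinamide is used.
- Whichever Rh2(PTAD)4 antipode gives 3S is taken as the catalyst in step 11.
- Compound 10 is drawn as the expected 2,4-trans isomer; any cis portion would only alter C2 of 12, which step 12 equilibrates to trans.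
- Compound 13 is taken as purchasable; otherwise it is one step from 2-bromo-4,6-dimethoxybenzaldehyde (BCl3, ortho-selective mono-demethylation).

**Route**

Step 1
Reactants: 1 5-bromo-2-hydroxy-3-methoxybenzaldehyde
Product: 2 5-bromo-3-methoxy-2-(methoxymethoxy)benzaldehyde
Conditions: MOMCl, i-Pr2NEt, CH2Cl2, 0 °C → rt
Reagents that add atoms: chloromethyl methyl ether, COCCl
Why: O-alkylation of the phenol (MOM protection) keeps a magnesium phenoxide out of steps 2–3 and is later removed in the same operation as the sulfinyl group.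

Step 2
Reactants: 2 5-bromo-3-methoxy-2-(methoxymethoxy)benzaldehyde; 3 (S)-2-methylpropane-2-sulfinamide
Product: 4 (S,E)-N-{[5-bromo-3-methoxy-2-(methoxymethoxy)phenyl]methylidene}-2-methylpropane-2-sulfinamide
Conditions: Ti(OEt)4, THF, rt
Reagents that add atoms: none
Why: Titanium-mediated condensation to the N-sulfinyl aldimine should give the E-imine, with Ti(OEt)4 acting as Lewis acid and water scavenger.

Step 3
Reactants: 4 the N-sulfinyl imine; 5 3,5-dimethoxyphenylmagnesium chloride
Product: 6 (S)-N-{(R)-[5-bromo-3-methoxy-2-(methoxymethoxy)phenyl](3,5-dimethoxyphenyl)methyl}-2-methylpropane-2-sulfinamide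
Conditions: 5 (THF solution), toluene, −45 °C; aq. NH4Cl
Reagents that add atoms: none
Why: Diastereoselective 1,2-addition of an aryl Grignard reagent to an N-tert-butanesulfinyl aldimine through the Mg–O=S chelated chair transition state, in which the (S)-sulfinyl group should direct the aryl to the face that makes the new carbon R.

Step 4
Reactants: 6 the sulfinamide
Product: 7 2-[(R)-amino(3,5-dimethoxyphenyl)methyl]-4-bromo-6-methoxyphenol
Conditions: HCl (4 M in dioxane), MeOH, 0 °C → rt; aq. NaHCO3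
Reagents that add atoms: none
Why: Acidic methanolysis should cleave the N–S bond and the MOM acetal together, while the benzhydryl C–N bond stays intact because the ammonium ion is a poor leaving group.

Step 5
Reactants: 7 the aminophenol; 8 4-methoxybenzaldehyde
Product: 10 (2S,4R)-6-bromo-4-(3,5-dimethoxyphenyl)-8-methoxy-2-(4-methoxyphenyl)-3-nitroso-3,4-dihydro-2H-1,3-benzoxazine, via NH-benzoxazine aminal 9 (not isolated)
Conditions: 8, 4 Å MS, CH2Cl2, rt; then t-BuONO, 0 °C → rt
Reagents that add atoms: tert-butyl nitrite, CC(C)(C)ON=O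
Why: Condensation gives the ring–chain tautomeric N,O-aminal and N-nitrosation (known for oxazolidines and tetrahydro-1,3-oxazines) should trap the ring form, the aminal carbon settling trans to C4 so that the C4 aryl is pseudoaxial and the C2 aryl pseudoequatorial (least A(1,3) strain against N–N=O).

Step 6
Reactants: 10 the N-nitroso benzoxazine
Product: 12 (2R,3R)-5-bromo-3-(3,5-dimethoxyphenyl)-7-methoxy-2-(4-methoxyphenyl)-2,3-dihydro-1-benzofuran, via isodiazene 11 (not isolated)
Conditions: Na2S2O4, NaOH, EtOH/THF/H2O, 60 °C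
Reagents that add atoms: none
Why: Proposed new method: dithionite in base should remove the nitroso oxygen to give the 1,1-diazene 11, which loses N2 because both carbons on nitrogen are radical-stabilising (C2 is α-oxy and p-anisyl-benzylic, C4 is doubly benzylic); the singlet 1,5-diradical (equally an oxocarbenium/diarylmethanide zwitterion), held by the O1–C8a=C4a arene tether, then collapses to the C2–C3 bond, so the six-membered benzoxazine contracts to the five-membered dihydrobenzofuran. The closest known reactions are the dithionite-mediated reductive N2 extrusion of N-nitrosodibenzylamines, including the stereospecific contraction of cis- and trans-N-nitroso-2,6-diphenylpiperidine to the 1,2-diphenylcyclopentanes, and the modern nitrogen deletion of secondary amines via isodiazenes; the nitrogen of an N,O-acetal has not been excised in this way. The single ring closure is a five-membered radical-pair (or ion-pair) recombination within the tether. No stereocentre is made from scratch: C3 derives from C4 of 10 (set in step 3) and C2 from the aminal carbon, both with retention, because collapse of the tethered pair should be faster than rotation about the aryl–C4 and O1–C2 bonds. The step needs N2 loss and C–C collapse to outrun 1,2-hydrogen shift to a hydrazone, cycloreversion to an o-quinone methide plus aryldiazomethane, and base-mediated α-deprotonation at C4; the double benzylic stabilisation, the absence of β-hydrogens (no disproportionation) and the short rigid tether should secure this.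

Step 7
Reactants: 13 2-bromo-6-hydroxy-4-methoxybenzaldehyde; 14 4-methoxybenzyl chloride
Product: 15 2-bromo-4-methoxy-6-[(4-methoxyphenyl)methoxy]benzaldehyde
Conditions: K2CO3, DMF, 60 °C
Reagents that add atoms: none
Why: Williamson ether synthesis; the 4-methoxybenzyl group is not a protecting group but the future C2 and its aryl substituent of the second dihydrobenzofuran.

Step 8
Reactants: 12 the bromo-dihydrobenzofuran; 15 the ring-A aldehyde
Product: 17 [2-bromo-4-methoxy-6-[(4-methoxyphenyl)methoxy]phenyl][(2R,3R)-3-(3,5-dimethoxyphenyl)-7-methoxy-2-(4-methoxyphenyl)-2,3-dihydro-1-benzofuran-5-yl]methanol (both carbinol epimers), via aryllithium 16 (not isolated)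
Conditions: n-BuLi, THF, −78 °C; then 15, −78 → −40 °C; aq. NH4Cl
Reagents that add atoms: none
Why: Br–Li exchange followed by 1,2-addition to the aldehyde, which at −78 °C should be faster than exchange at the aryl bromide of 15; the carbinol centre is left uncontrolled because it is oxidised next.

Step 9
Reactants: 17 the diaryl carbinol
Product: 18 [2-bromo-4-methoxy-6-[(4-methoxyphenyl)methoxy]phenyl][(2R,3R)-3-(3,5-dimethoxyphenyl)-7-methoxy-2-(4-methoxyphenyl)-2,3-dihydro-1-benzofuran-5-yl]methanone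
Conditions: Dess–Martin periodinane, NaHCO3, CH2Cl2, rt
Reagents that add atoms: none
Why: Buffered Dess–Martin oxidation of a diaryl carbinol, which should leave the electron-rich arenes and the benzylic ethers alone.

Step 10
Reactants: 18 the diaryl ketone
Product: 19 hydrazone of 18 (E/Z mixture)
Conditions: N2H4·H2O (excess), AcOH (cat.), n-BuOH, 110 °C
Reagents that add atoms: hydrazine, NN
Why: Acid-catalysed hydrazone condensation, driven with excess hydrazine and heat because one aryl group carries two ortho substituents.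

Step 11
Reactants: 19 the hydrazone
Product: 21 (2R,3S)-4-bromo-3-[(2R,3R)-3-(3,5-dimethoxyphenyl)-7-methoxy-2-(4-methoxyphenyl)-2,3-dihydro-1-benzofuran-5-yl]-6-methoxy-2-(4-methoxyphenyl)-2,3-dihydro-1-benzofuran, via diaryldiazomethane 20 (not isolated)
Conditions: MnO2, CH2Cl2, 0 °C → rt, filter; then Rh2(PTAD)4 (1 mol %, antipode chosen for 3S in the new ring), CH2Cl2, 0 °C
Reagents that add atoms: none
Why: Oxidation to the diaryldiazomethane and Rh(II)-catalysed enantioselective intramolecular 1,5 C–H insertion of the donor/donor carbene into the benzylic O–CH2 bond (precedented for 2,3-diaryl-dihydrobenzofurans of the resveratrol series), in which the chiral carboxylate catalyst sets C3 as S and the concerted insertion gives the 2,3-cis ring.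

Step 12
Reactants: 21 the cis,trans bis(dihydrobenzofuran) bromide
Product: 23 (2S,3S)-6-acetoxy-2-(4-acetoxyphenyl)-3-[(2R,3R)-7-acetoxy-2-(4-acetoxyphenyl)-3-(3,5-diacetoxyphenyl)-2,3-dihydro-1-benzofuran-5-yl]-4-bromo-2,3-dihydro-1-benzofuran, via trans-hexaphenol 22 (not isolated)
Conditions: BBr3, CH2Cl2, −78 °C → rt; H2O; then Ac2O, pyridine, DMAP, rt
Reagents that add atoms: acetic anhydride, CC(=O)OC(C)=O
Why: BBr3 cleavage of the six aryl methyl ethers (precedented on dihydrobenzofuran stilbenoid oligomers) should at the same time ionise the C2–O bond of the cis ring reversibly to a p-quinone-methide-type cation that recloses to the more stable trans ring with C3 untouched, and the air-sensitive hexaphenol is acetylated at once.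

Step 13
Reactants: 23 the hexaacetate bromide; 24 4-ethenylphenyl acetate
Product: 25 4-[(E)-2-{(2S,3S)-6-acetoxy-2-(4-acetoxyphenyl)-3-[(2R,3R)-7-acetoxy-2-(4-acetoxyphenyl)-3-(3,5-diacetoxyphenyl)-2,3-dihydro-1-benzofuran-5-yl]-2,3-dihydro-1-benzofuran-4-yl}ethenyl]phenyl acetate
Conditions: Pd[P(t-Bu)3]2 (5 mol %), Cy2NMe, dioxane, 80 °C
Reagents that add atoms: none
Why: Mizoroki–Heck reaction (precedented for acetate-protected stilbenes) in which syn-insertion and β-hydride elimination give the E-alkene, the acid-sensitive stilbene being introduced only after all Lewis-acid chemistry.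

Step 14
Reactants: 25 the heptaacetate
Product: 26 (2S,3S)-3-[(2R,3R)-3-(3,5-dihydroxyphenyl)-7-hydroxy-2-(4-hydroxyphenyl)-2,3-dihydro-1-benzofuran-5-yl]-2-(4-hydroxyphenyl)-4-[(E)-2-(4-hydroxyphenyl)ethenyl]-2,3-dihydro-1-benzofuran-6-ol
Conditions: K2CO3 (cat.), MeOH/THF, 0 °C → rt, argon, dark; AcOH
Reagents that add atoms: none
Why: Base-catalysed transesterification of the aryl acetates with methanol should free the seven phenols without touching the stilbene or either dihydrobenzofuran.

**Compound list**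
1 | 5-bromo-2-hydroxy-3-methoxybenzaldehyde | O=Cc1cc(Br)cc(OC)c1O | starting material
2 | 5-bromo-3-methoxy-2-(methoxymethoxy)benzaldehyde | O=Cc1cc(Br)cc(OC)c1OCOC | intermediate
3 | (S)-2-methylpropane-2-sulfinamide | CC(C)(C)[S@](=O)N | starting material
4 | (S,E)-N-{[5-bromo-3-methoxy-2-(methoxymethoxy)phenyl]methylidene}-2-methylpropane-2-sulfinamide | CC(C)(C)[S@](=O)/N=C/c1cc(Br)cc(OC)c1OCOC | intermediate
5 | 3,5-dimethoxyphenylmagnesium chloride (THF solution) | COc1cc(OC)cc([Mg]Cl)c1 | starting material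
6 | (S)-N-{(R)-[5-bromo-3-methoxy-2-(methoxymethoxy)phenyl](3,5-dimethoxyphenyl)methyl}-2-methylpropane-2-sulfinamide | Brc1cc(OC)c(OCOC)c(c1)[C@@H](c1cc(OC)cc(OC)c1)N[S@@](=O)C(C)(C)C | intermediate
7 | 2-[(R)-amino(3,5-dimethoxyphenyl)methyl]-4-bromo-6-methoxyphenol | Brc1cc(OC)c(O)c(c1)[C@@H](c1cc(OC)cc(OC)c1)N | intermediate
8 | 4-methoxybenzaldehyde | COc1ccc(C=O)cc1 | starting material
9 | (4R)-6-bromo-4-(3,5-dimethoxyphenyl)-8-methoxy-2-(4-methoxyphenyl)-3,4-dihydro-2H-1,3-benzoxazine (C2 epimers, in equilibrium with the open-chain imine; not isolated) | Brc1cc(OC)c2c(c1)[C@@H](c1cc(OC)cc(OC)c1)NC(c1ccc(OC)cc1)O2 | intermediate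
10 | (2S,4R)-6-bromo-4-(3,5-dimethoxyphenyl)-8-methoxy-2-(4-methoxyphenyl)-3-nitroso-3,4-dihydro-2H-1,3-benzoxazine | Brc1cc(OC)c2c(c1)[C@@H](c1cc(OC)cc(OC)c1)N(N=O)[C@H](c1ccc(OC)cc1)O2 | intermediate
11 | 1,1-diazene (isodiazene) at N3 of the (2S,4R)-benzoxazine of 10 (not isolated) | Brc1cc(OC)c2c(c1)[C@@H](c1cc(OC)cc(OC)c1)[N+](=[N-])[C@H](c1ccc(OC)cc1)O2 | intermediate
12 | (2R,3R)-5-bromo-3-(3,5-dimethoxyphenyl)-7-methoxy-2-(4-methoxyphenyl)-2,3-dihydro-1-benzofuran | Brc1cc(OC)c2c(c1)[C@@H](c1cc(OC)cc(OC)c1)[C@H](c1ccc(OC)cc1)O2 | intermediate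
13 | 2-bromo-6-hydroxy-4-methoxybenzaldehyde | O=Cc1c(O)cc(OC)cc1Br | starting material
14 | 4-methoxybenzyl chloride | COc1ccc(CCl)cc1 | starting material
15 | 2-bromo-4-methoxy-6-[(4-methoxyphenyl)methoxy]benzaldehyde | O=Cc1c(OCc2ccc(OC)cc2)cc(OC)cc1Br | intermediate
16 | [(2R,3R)-3-(3,5-dimethoxyphenyl)-7-methoxy-2-(4-methoxyphenyl)-2,3-dihydro-1-benzofuran-5-yl]lithium (not isolated) | [Li]c1cc(OC)c2c(c1)[C@@H](c1cc(OC)cc(OC)c1)[C@H](c1ccc(OC)cc1)O2 | intermediate
17 | [2-bromo-4-methoxy-6-[(4-methoxyphenyl)methoxy]phenyl][(2R,3R)-3-(3,5-dimethoxyphenyl)-7-methoxy-2-(4-methoxyphenyl)-2,3-dihydro-1-benzofuran-5-yl]methanol (carbinol epimers) | Brc1cc(OC)cc(OCc2ccc(OC)cc2)c1C(O)c1cc(OC)c2c(c1)[C@@H](c1cc(OC)cc(OC)c1)[C@H](c1ccc(OC)cc1)O2 | intermediate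
18 | [2-bromo-4-methoxy-6-[(4-methoxyphenyl)methoxy]phenyl][(2R,3R)-3-(3,5-dimethoxyphenyl)-7-methoxy-2-(4-methoxyphenyl)-2,3-dihydro-1-benzofuran-5-yl]methanone | Brc1cc(OC)cc(OCc2ccc(OC)cc2)c1C(=O)c1cc(OC)c2c(c1)[C@@H](c1cc(OC)cc(OC)c1)[C@H](c1ccc(OC)cc1)O2 | intermediate
19 | hydrazone of 18 (E/Z mixture) | Brc1cc(OC)cc(OCc2ccc(OC)cc2)c1C(=NN)c1cc(OC)c2c(c1)[C@@H](c1cc(OC)cc(OC)c1)[C@H](c1ccc(OC)cc1)O2 | intermediate
20 | (2R,3R)-5-{[2-bromo-4-methoxy-6-[(4-methoxyphenyl)methoxy]phenyl](diazo)methyl}-3-(3,5-dimethoxyphenyl)-7-methoxy-2-(4-methoxyphenyl)-2,3-dihydro-1-benzofuran (not isolated) | Brc1cc(OC)cc(OCc2ccc(OC)cc2)c1C(=[N+]=[N-])c1cc(OC)c2c(c1)[C@@H](c1cc(OC)cc(OC)c1)[C@H](c1ccc(OC)cc1)O2 | intermediate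
21 | (2R,3S)-4-bromo-3-[(2R,3R)-3-(3,5-dimethoxyphenyl)-7-methoxy-2-(4-methoxyphenyl)-2,3-dihydro-1-benzofuran-5-yl]-6-methoxy-2-(4-methoxyphenyl)-2,3-dihydro-1-benzofuran (new ring 2,3-cis) | Brc1cc(OC)cc2c1[C@H](c1cc(OC)c3c(c1)[C@@H](c1cc(OC)cc(OC)c1)[C@H](c1ccc(OC)cc1)O3)[C@H](c1ccc(OC)cc1)O2 | intermediate
22 | (2S,3S)-4-bromo-3-[(2R,3R)-3-(3,5-dihydroxyphenyl)-7-hydroxy-2-(4-hydroxyphenyl)-2,3-dihydro-1-benzofuran-5-yl]-2-(4-hydroxyphenyl)-2,3-dihydro-1-benzofuran-6-ol (not isolated) | Brc1cc(O)cc2c1[C@H](c1cc(O)c3c(c1)[C@@H](c1cc(O)cc(O)c1)[C@H](c1ccc(O)cc1)O3)[C@@H](c1ccc(O)cc1)O2 | intermediate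
23 | (2S,3S)-6-acetoxy-2-(4-acetoxyphenyl)-3-[(2R,3R)-7-acetoxy-2-(4-acetoxyphenyl)-3-(3,5-diacetoxyphenyl)-2,3-dihydro-1-benzofuran-5-yl]-4-bromo-2,3-dihydro-1-benzofuran | Brc1cc(OC(C)=O)cc2c1[C@H](c1cc(OC(C)=O)c3c(c1)[C@@H](c1cc(OC(C)=O)cc(OC(C)=O)c1)[C@H](c1ccc(OC(C)=O)cc1)O3)[C@@H](c1ccc(OC(C)=O)cc1)O2 | intermediate
24 | 4-ethenylphenyl acetate (4-acetoxystyrene) | C=Cc1ccc(OC(C)=O)cc1 | starting material
25 | heptaacetate of 26 (name as in step 13) | CC(=O)Oc1ccc(/C=C/c2cc(OC(C)=O)cc3c2[C@H](c2cc(OC(C)=O)c4c(c2)[C@@H](c2cc(OC(C)=O)cc(OC(C)=O)c2)[C@H](c2ccc(OC(C)=O)cc2)O4)[C@@H](c2ccc(OC(C)=O)cc2)O3)cc1 | intermediate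
26 | (2S,3S)-3-[(2R,3R)-3-(3,5-dihydroxyphenyl)-7-hydroxy-2-(4-hydroxyphenyl)-2,3-dihydro-1-benzofuran-5-yl]-2-(4-hydroxyphenyl)-4-[(E)-2-(4-hydroxyphenyl)ethenyl]-2,3-dihydro-1-benzofuran-6-ol | Oc1ccc(/C=C/c2cc(O)cc3c2[C@H](c2cc(O)c4c(c2)[C@@H](c2cc(O)cc(O)c2)[C@H](c2ccc(O)cc2)O4)[C@@H](c2ccc(O)cc2)O3)cc1 | target

**Step count**
Total: 14 steps. Longest linear sequence: 13 steps (steps 1–6 and 8–14; step 7 is a one-step side branch).

**Steps most likely to fail**

1. Step 6 (Proposed new method). The isodiazene may tautomerise to a hydrazone by 1,2-hydrogen shift, or fragment by cycloreversion to an o-quinone methide and an aryldiazomethane (loss of the C3 configuration). The hot base may also deprotonate the nitrosamine at C4, or the reduction may stop short of nitrogen loss. Fallback with known chemistry, closing the ring in its final size by carbene C–H insertion: it sets out from 1 and returns at 12. O-Alkylation of 1 with 14 (K2CO3, DMF) should give 5-bromo-3-methoxy-2-[(4-methoxyphenyl)methoxy]benzaldehyde F1; addition of 5 gives [5-bromo-3-methoxy-2-[(4-methoxyphenyl)methoxy]phenyl](3,5-dimethoxyphenyl)methanol F2; Dess–Martin oxidation gives the corresponding methanone F3; hydrazine gives its hydrazone F4; MnO2 gives 5-bromo-1-[diazo(3,5-dimethoxyphenyl)methyl]-3-methoxy-2-[(4-methoxyphenyl)methoxy]benzene F5. With the Rh2(PTAD)4 antipode that delivers 3R, F5 should insert into the benzylic O–CH2 bond to give cis-configured (2S,3R)-5-bromo-3-(3,5-dimethoxyphenyl)-7-methoxy-2-(4-methoxyphenyl)-2,3-dihydro-1-benzofuran F6. Acid-mediated epimerisation at C2 (TFA, CH2Cl2, reversible benzylic C–O ionisation) then gives 12.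

2. Step 10. Condensation at a carbonyl shielded by an ortho-bromine and an ortho-benzyloxy group may stall, or the hydrazone may go on to the azine; the same crowding could later erode the selectivity of the carbene insertion. Fallback, setting out from 18 and returning at 23: intramolecular carbanion–carbonyl condensation of the benzylic O–CH2 group onto the ketone (phosphazene base P4-t-Bu, toluene, heat) should give 4-bromo-3-[(2R,3R)-3-(3,5-dimethoxyphenyl)-7-methoxy-2-(4-methoxyphenyl)-2,3-dihydro-1-benzofuran-5-yl]-6-methoxy-2-(4-methoxyphenyl)-1-benzofuran F7. Ionic hydrogenation (Et3SiH, TFA) should give the trans-dihydrobenzofuran as two diastereomers that differ at both new centres, since nothing controls C3 here. After separation by preparative HPLC, the (2S,3S) isomer, (2S,3S)-4-bromo-3-[(2R,3R)-3-(3,5-dimethoxyphenyl)-7-methoxy-2-(4-methoxyphenyl)-2,3-dihydro-1-benzofuran-5-yl]-6-methoxy-2-(4-methoxyphenyl)-2,3-dihydro-1-benzofuran F8, is taken through the conditions of step 12 to 23.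

3. Step 13. Oxidative addition at the electron-rich C4–Br bond next to the crowded C3 may be slow, leaving time for acetate transfer to the amine base, catalyst deactivation by liberated phenoxide, or 1,1-arylation of the styrene. Fallback, setting out from 23 and returning at 25, reverses the roles of the Heck partners: Stille coupling with tributyl(vinyl)stannane (Pd(PPh3)4, toluene, 100 °C) should give (2S,3S)-6-acetoxy-2-(4-acetoxyphenyl)-3-[(2R,3R)-7-acetoxy-2-(4-acetoxyphenyl)-3-(3,5-diacetoxyphenyl)-2,3-dihydro-1-benzofuran-5-yl]-4-ethenyl-2,3-dihydro-1-benzofuran F9. Heck arylation of this styrene with the more reactive 4-iodophenyl acetate (CC(=O)Oc1ccc(I)cc1; Pd(OAc)2, PPh3, Et3N, MeCN, 85 °C) then gives 25.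

**Further compounds**
F1 | step 6 | 5-bromo-3-methoxy-2-[(4-methoxyphenyl)methoxy]benzaldehyde | O=Cc1cc(Br)cc(OC)c1OCc1ccc(OC)cc1
F2 | step 6 | [5-bromo-3-methoxy-2-[(4-methoxyphenyl)methoxy]phenyl](3,5-dimethoxyphenyl)methanol (racemic) | OC(c1cc(OC)cc(OC)c1)c1cc(Br)cc(OC)c1OCc1ccc(OC)cc1
F3 | step 6 | [5-bromo-3-methoxy-2-[(4-methoxyphenyl)methoxy]phenyl](3,5-dimethoxyphenyl)methanone | O=C(c1cc(OC)cc(OC)c1)c1cc(Br)cc(OC)c1OCc1ccc(OC)cc1
F4 | step 6 | hydrazone of F3 | NN=C(c1cc(OC)cc(OC)c1)c1cc(Br)cc(OC)c1OCc1ccc(OC)cc1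
F5 | step 6 | 5-bromo-1-[diazo(3,5-dimethoxyphenyl)methyl]-3-methoxy-2-[(4-methoxyphenyl)methoxy]benzene | [N-]=[N+]=C(c1cc(OC)cc(OC)c1)c1cc(Br)cc(OC)c1OCc1ccc(OC)cc1
F6 | step 6 | (2S,3R)-5-bromo-3-(3,5-dimethoxyphenyl)-7-methoxy-2-(4-methoxyphenyl)-2,3-dihydro-1-benzofuran | Brc1cc(OC)c2c(c1)[C@@H](c1cc(OC)cc(OC)c1)[C@@H](c1ccc(OC)cc1)O2
F7 | step 10 | 4-bromo-3-[(2R,3R)-3-(3,5-dimethoxyphenyl)-7-methoxy-2-(4-methoxyphenyl)-2,3-dihydro-1-benzofuran-5-yl]-6-methoxy-2-(4-methoxyphenyl)-1-benzofuran | Brc1cc(OC)cc2oc(-c3ccc(OC)cc3)c(-c3cc(OC)c4c(c3)[C@@H](c3cc(OC)cc(OC)c3)[C@H](c3ccc(OC)cc3)O4)c12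
F8 | step 10 | (2S,3S)-4-bromo-3-[(2R,3R)-3-(3,5-dimethoxyphenyl)-7-methoxy-2-(4-methoxyphenyl)-2,3-dihydro-1-benzofuran-5-yl]-6-methoxy-2-(4-methoxyphenyl)-2,3-dihydro-1-benzofuran | Brc1cc(OC)cc2c1[C@H](c1cc(OC)c3c(c1)[C@@H](c1cc(OC)cc(OC)c1)[C@H](c1ccc(OC)cc1)O3)[C@@H](c1ccc(OC)cc1)O2
F9 | step 13 | (2S,3S)-6-acetoxy-2-(4-acetoxyphenyl)-3-[(2R,3R)-7-acetoxy-2-(4-acetoxyphenyl)-3-(3,5-diacetoxyphenyl)-2,3-dihydro-1-benzofuran-5-yl]-4-ethenyl-2,3-dihydro-1-benzofuran | C=Cc1cc(OC(C)=O)cc2c1[C@H](c1cc(OC(C)=O)c3c(c1)[C@@H](c1cc(OC(C)=O)cc(OC(C)=O)c1)[C@H](c1ccc(OC(C)=O)cc1)O3)[C@@H](c1ccc(OC(C)=O)cc1)O2
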